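**Plan**

1. Retrosynthesis: the 2'-O–Ts, 5-O–H (back to 5-O–Me) and 3-O–Me bonds are cut first, leading to 3-iodoflavone 13; then O1–C2 and C3–I (ring C) are cut to ynone 12; then the C3–C4 acyl–alkynyl bond to acid 7 and alkyne 10; last the aryl–CO2H bond of 7 to pentamethoxybenzene 5.
2. Forward: rings A and B are bought as benzenoid compounds (1 and 8). Ring A is oxygenated to 5 and carboxylated, ring B is tosylated and homologated to the arylacetylene, an acyl Sonogashira coupling joins them, and ring C is the only ring that is built (step 8).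
3. Enabling feature: in 12 the carbonyl carbon (future C4) and the ipso carbon (future C4a) lie on the mirror axis of the pentamethoxyphenyl ring, so the two ortho methoxyls are equivalent. Whichever oxygen becomes O1, the other stays as the C5 oxygen and C6–C8 keep their methoxyls; the electrophile that triggers closure remains on C3 as iodine, the handle for the 3-methoxyl.
4. End game: C3–I to C3–OH to C3–OMe, chelation-controlled 5-O-demethylation, detosylation.
5. Stereochemistry: the target has no stereocentre and no hindered axis, so nothing has to be set; all control is regio- and chemoselectivity.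

Key step: step 8

**Route**

Step 1
Reactants: 1 3,4,5-trimethoxyphenol
Product: 2 6-hydroxy-2,3,4-trimethoxybenzaldehyde
Conditions: MgCl2, Et3N, (CH2O)n, MeCN, reflux; 1 M HCl work-up
Reagents that add atoms: paraformaldehyde (formaldehyde), C=O
Why: Magnesium phenoxide-directed ortho-formylation (Casnati–Skattebøl) delivers formaldehyde next to the hydroxyl, and since both ortho positions of 1 are equivalent a single salicylaldehyde should result.

Step 2
Reactants: 2 6-hydroxy-2,3,4-trimethoxybenzaldehyde
Product: 4 3,4,5-trimethoxybenzene-1,2-diol, via aryl formate 3 (not isolated)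
Conditions: 30% aq. H2O2, NaOH, H2O–THF, 0 °C → rt, under argon; then HCl to pH 2
Reagents that add atoms: hydrogen peroxide, OO
Why: Dakin oxidation, in which the hydroperoxide adduct of the ortho-hydroxybenzaldehyde undergoes aryl migration to formate 3 that is saponified in the same alkaline medium, with air excluded so that the electron-rich catechol is not oxidised further.

Step 3
Reactants: 4 3,4,5-trimethoxybenzene-1,2-diol
Product: 5 pentamethoxybenzene
Conditions: MeI (excess), K2CO3, DMF, rt → 40 °C, under argon
Reagents that add atoms: iodomethane, CI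
Why: Williamson O-methylation of both phenoxides with excess methyl iodide should proceed to completion on this unhindered catechol.

Step 4
Reactants: 5 pentamethoxybenzene
Product: 7 pentamethoxybenzoic acid, via pentamethoxyphenyllithium 6 (not isolated)
Conditions: n-BuLi, TMEDA, THF, 0 °C; CO2, −78 °C → rt; aq. HCl
Reagents that add atoms: carbon dioxide, O=C=O
Why: Directed ortho-metalation, since the only ring hydrogen of 5 is flanked by two methoxy groups and should be removed cleanly by n-BuLi/TMEDA, followed by carboxylation of the aryllithium.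

Step 5
Reactants: 8 2-hydroxy-4-methoxybenzaldehyde
Product: 9 2-formyl-5-methoxyphenyl 4-methylbenzenesulfonate
Conditions: TsCl, Et3N, DMAP (cat.), CH2Cl2, 0 °C → rt
Reagents that add atoms: p-toluenesulfonyl chloride, Cc1ccc(S(=O)(=O)Cl)cc1
Why: DMAP-catalysed O-sulfonylation of the phenol installs an electron-withdrawing, non-nucleophilic mask on the future 2'-oxygen that is needed for the selectivity of step 8.

Step 6
Reactants: 9 2-formyl-5-methoxyphenyl 4-methylbenzenesulfonate
Product: 10 2-ethynyl-5-methoxyphenyl 4-methylbenzenesulfonate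
Conditions: dimethyl (1-diazo-2-oxopropyl)phosphonate, K2CO3, MeOH, 0 °C → rt
Reagents that add atoms: Ohira–Bestmann reagent, CC(=O)C(=[N+]=[N-])P(=O)(OC)OC
Why: Seyferth–Gilbert homologation in the Ohira–Bestmann variant converts the aldehyde into the terminal alkyne with carbonate in methanol at or below room temperature, which should be too mild to methanolyse an aryl tosylate (that needs prolonged reflux).

Step 7
Reactants: 7 pentamethoxybenzoic acid; 10 2-ethynyl-5-methoxyphenyl 4-methylbenzenesulfonate
Product: 12 3-[4-methoxy-2-(tosyloxy)phenyl]-1-(pentamethoxyphenyl)prop-2-yn-1-one, via pentamethoxybenzoyl chloride 11 (not isolated)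
Conditions: (COCl)2, DMF (cat.), CH2Cl2, 0 °C → rt, evaporate; then 10, PdCl2(PPh3)2 (cat.), CuI (cat.), Et3N, degassed THF, rt
Reagents that add atoms: none
Why: Acid chloride formation followed by acyl Sonogashira coupling, in which Pd(0) inserts into the C(O)–Cl bond and the copper acetylide transmetalates, should give the ynone at room temperature without touching the aryl tosylate.

Step 8
Reactants: 12 3-[4-methoxy-2-(tosyloxy)phenyl]-1-(pentamethoxyphenyl)prop-2-yn-1-one
Product: 13 3-iodo-5,6,7,8,4'-pentamethoxy-2'-(tosyloxy)flavone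
Conditions: ICl (1.5 equiv), CH2Cl2, −78 °C → rt; aq. Na2S2O3
Reagents that add atoms: iodine monochloride, ClI
Why: ICl delivers I+ to the ynone triple bond, and the positive charge develops at the alkyne carbon bonded to ring B (future C2), where the para 4'-methoxyl stabilises it while the carbonyl disfavours charge at the other carbon (future C3). One ortho methoxy oxygen of the aroyl group attacks this carbon anti to iodine in a 6-endo-dig closure that forms O1–C2 and C3–I, and chloride then removes the methyl group of the resulting oxonium ion by SN2 as chloromethane, leaving the aromatic chromone ring C. The closest known reaction type is the ICl-induced demethylative cyclisation of 2-methoxyaryl alkynones to 3-iodochromones. No stereocentre is formed. The step needs 6-endo rather than 5-exo closure (secured by the charge distribution just described), attack by a ring A oxygen rather than by the 2'-oxygen (secured by the sulfonyl group, which makes that oxygen non-nucleophilic), and iodination of the alkyne rather than of an arene (ring A has no C–H left and ring B is deactivated by the tosylate and the ynone). Because C4 lies on the mirror axis of the pentamethoxyphenyl ring, both ortho methoxyls are equivalent and either closure gives the same 5,6,7,8-tetramethoxy product.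

Step 9
Reactants: 13 3-iodo-5,6,7,8,4'-pentamethoxy-2'-(tosyloxy)flavone
Product: 16 3-hydroxy-5,6,7,8,4'-pentamethoxy-2'-(tosyloxy)flavone, via 3-magnesioflavone 14 (not isolated), via dimethyl boronate 15 (not isolated)
Conditions: iPrMgCl·LiCl (1.1 equiv), THF, −78 °C; B(OMe)3, −78 → 0 °C; AcOH, 30% aq. H2O2, 0 °C → rt
Reagents that add atoms: hydrogen peroxide, OO
Why: Iodine–magnesium exchange at the electron-poor alkenyl iodide (fast at −78 °C and tolerant of the vinylogous ester carbonyl and the aryl sulfonate), trapping with trimethyl borate and oxidative 1,2-migration from boron to oxygen should replace iodine by hydroxyl at C3, borylation–oxidation of 3-metalated flavones being an established entry to flavonols.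

Step 10
Reactants: 16 3-hydroxy-5,6,7,8,4'-pentamethoxy-2'-(tosyloxy)flavone
Product: 17 3,5,6,7,8,4'-hexamethoxy-2'-(tosyloxy)flavone
Conditions: MeI, K2CO3, acetone, reflux
Reagents that add atoms: iodomethane, CI
Why: Williamson O-methylation of the acidic 3-hydroxyl, under conditions where the tosylate should survive because carbonate in acetone offers no nucleophile for sulfur.

Step 11
Reactants: 17 3,5,6,7,8,4'-hexamethoxy-2'-(tosyloxy)flavone
Product: 18 5-hydroxy-3,6,7,8,4'-pentamethoxy-2'-(tosyloxy)flavone
Conditions: BCl3 (1 M in CH2Cl2, 1.2–1.5 equiv), CH2Cl2, −78 → 0 °C; H2O/MeOH work-up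
Reagents that add atoms: none
Why: Chelation-controlled Lewis acid demethylation, in which BCl3 bridges the C4 carbonyl and the peri 5-methoxyl in a six-membered chelate and chloride removes only that methyl group at low temperature, as is usual for 5-methoxyflavones, while the 3-methoxyl, the other aryl methyl ethers and the sulfonate should stay intact.

Step 12
Reactants: 18 5-hydroxy-3,6,7,8,4'-pentamethoxy-2'-(tosyloxy)flavone
Product: 19 5,2'-dihydroxy-3,6,7,8,4'-pentamethoxyflavone
Conditions: K2CO3 (excess), MeOH, reflux; then dilute HCl to pH 4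
Reagents that add atoms: none
Why: Base-mediated methanolysis of the aryl sulfonate (methoxide attacks sulfur and the phenoxide leaves) should free the 2'-hydroxyl, with the methyl ethers and the chelated 5-hydroxyl inert and the methyl tosylate formed consumed by the excess methanolic base.

**Compound list**

1 | 3,4,5-trimethoxyphenol | COc1cc(O)cc(OC)c1OC | starting material
2 | 6-hydroxy-2,3,4-trimethoxybenzaldehyde | COc1cc(O)c(C=O)c(OC)c1OC | intermediate
3 | 6-hydroxy-2,3,4-trimethoxyphenyl formate | COc1cc(O)c(OC=O)c(OC)c1OC | intermediate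
4 | 3,4,5-trimethoxybenzene-1,2-diol | COc1cc(O)c(O)c(OC)c1OC | intermediate
5 | pentamethoxybenzene | COc1cc(OC)c(OC)c(OC)c1OC | intermediate
6 | pentamethoxyphenyllithium | [Li]c1c(OC)c(OC)c(OC)c(OC)c1OC | intermediate
7 | pentamethoxybenzoic acid | OC(=O)c1c(OC)c(OC)c(OC)c(OC)c1OC | intermediate
8 | 2-hydroxy-4-methoxybenzaldehyde | COc1ccc(C=O)c(O)c1 | starting material
9 | 2-formyl-5-methoxyphenyl 4-methylbenzenesulfonate | COc1ccc(C=O)c(OS(=O)(=O)c2ccc(C)cc2)c1 | intermediate
10 | 2-ethynyl-5-methoxyphenyl 4-methylbenzenesulfonate | COc1ccc(C#C)c(OS(=O)(=O)c2ccc(C)cc2)c1 | intermediate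
11 | pentamethoxybenzoyl chloride | ClC(=O)c1c(OC)c(OC)c(OC)c(OC)c1OC | intermediate
12 | 3-[4-methoxy-2-(tosyloxy)phenyl]-1-(pentamethoxyphenyl)prop-2-yn-1-one | COc1ccc(C#CC(=O)c2c(OC)c(OC)c(OC)c(OC)c2OC)c(OS(=O)(=O)c2ccc(C)cc2)c1 | intermediate
13 | 3-iodo-5,6,7,8-tetramethoxy-2-[4-methoxy-2-(tosyloxy)phenyl]chromen-4-one | COc1ccc(-c2oc3c(OC)c(OC)c(OC)c(OC)c3c(=O)c2I)c(OS(=O)(=O)c2ccc(C)cc2)c1 | intermediate
14 | chloro{5,6,7,8-tetramethoxy-2-[4-methoxy-2-(tosyloxy)phenyl]-4-oxochromen-3-yl}magnesium | COc1ccc(-c2oc3c(OC)c(OC)c(OC)c(OC)c3c(=O)c2[Mg]Cl)c(OS(=O)(=O)c2ccc(C)cc2)c1 | intermediate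
15 | dimethyl {5,6,7,8-tetramethoxy-2-[4-methoxy-2-(tosyloxy)phenyl]-4-oxochromen-3-yl}boronate | COc1ccc(-c2oc3c(OC)c(OC)c(OC)c(OC)c3c(=O)c2B(OC)OC)c(OS(=O)(=O)c2ccc(C)cc2)c1 | intermediate
16 | 3-hydroxy-5,6,7,8-tetramethoxy-2-[4-methoxy-2-(tosyloxy)phenyl]chromen-4-one | COc1ccc(-c2oc3c(OC)c(OC)c(OC)c(OC)c3c(=O)c2O)c(OS(=O)(=O)c2ccc(C)cc2)c1 | intermediate
17 | 3,5,6,7,8-pentamethoxy-2-[4-methoxy-2-(tosyloxy)phenyl]chromen-4-one | COc1ccc(-c2oc3c(OC)c(OC)c(OC)c(OC)c3c(=O)c2OC)c(OS(=O)(=O)c2ccc(C)cc2)c1 | intermediate
18 | 5-hydroxy-3,6,7,8-tetramethoxy-2-[4-methoxy-2-(tosyloxy)phenyl]chromen-4-one | COc1ccc(-c2oc3c(OC)c(OC)c(OC)c(O)c3c(=O)c2OC)c(OS(=O)(=O)c2ccc(C)cc2)c1 | intermediate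
19 | 5-hydroxy-2-(2-hydroxy-4-methoxyphenyl)-3,6,7,8-tetramethoxychromen-4-one (5,2'-dihydroxy-3,6,7,8,4'-pentamethoxyflavone) | COc1ccc(-c2oc3c(OC)c(OC)c(OC)c(O)c3c(=O)c2OC)c(O)c1 | target

**Summary**

Total step count: 12.
Longest linear sequence: 10 steps (steps 1–4 and 7–12, from 1); the alkyne branch (steps 5–6) joins at step 7.

**Steps most likely to fail**

Step 9 (iodine to hydroxyl at C3). The C3 organomagnesium may be protonated, may open ring C by β-elimination of O1, or may attack the sulfonyl sulfur of the neighbouring tosylate before it is borylated. The fallback sets out from 13 and comes back at 16, and avoids a carbanion altogether. A palladium-catalysed Miyaura borylation of 13 (B2pin2, PdCl2(dppf), KOAc, dioxane, 80 °C) would give the 3-pinacolboronate 5,6,7,8-tetramethoxy-2-[4-methoxy-2-(tosyloxy)phenyl]-3-(pinacolboryl)chromen-4-one F1. Sodium perborate in THF–water at room temperature would then oxidise F1 to flavonol 16.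

Step 8 (key cyclisation). Iodination of ring B, or plain addition of ICl across the triple bond, could outrun ring closure, because the two ortho substituents twist the aroyl group and slow the approach of the methoxy oxygen. The fallback sets out from 12 and comes back at 16, bypassing steps 8 and 9; it keeps the O1–C2 closure but introduces the C3 oxygen by oxidation instead of through the iodide.
- One equivalent of BCl3 in CH2Cl2 at −78 °C should remove a single ortho methyl group by chelation to the ketone, giving 1-(2-hydroxy-3,4,5,6-tetramethoxyphenyl)-3-[4-methoxy-2-(tosyloxy)phenyl]prop-2-yn-1-one F2.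
- Catalytic DMAP in DMF should close F2 by 6-endo oxa-Michael addition to 5,6,7,8-tetramethoxy-2-[4-methoxy-2-(tosyloxy)phenyl]chromen-4-one F3.
- Dimethyldioxirane in acetone/CH2Cl2 should epoxidise the C2=C3 bond of F3 to the racemic cis-fused 2,3-epoxyflavanone F4, which a trace of TsOH should isomerise to flavonol 16.

Step 11 (5-O-demethylation). A second methyl group may be lost (the 3-methoxyl through the five-membered chelate, or the 6-methoxyl once the 5-oxygen carries boron), or the reaction may stall. The fallback sets out from 16 and comes back at 18, with the order of methylation and demethylation reversed. BCl3 (excess, CH2Cl2, 0 °C → rt) applied to flavonol 16, where no 3-methoxyl can be lost, should give 3,5-dihydroxy-6,7,8-trimethoxy-2-[4-methoxy-2-(tosyloxy)phenyl]chromen-4-one F5. One equivalent of MeI with K2CO3 in acetone at room temperature should then methylate only the 3-hydroxyl, because the 5-hydroxyl is held in the strong six-membered hydrogen bond to the C4 carbonyl; this gives 18.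

**Further compounds**

F1 | step 9 | 5,6,7,8-tetramethoxy-2-[4-methoxy-2-(tosyloxy)phenyl]-3-(4,4,5,5-tetramethyl-1,3,2-dioxaborolan-2-yl)chromen-4-one | COc1ccc(-c2oc3c(OC)c(OC)c(OC)c(OC)c3c(=O)c2B2OC(C)(C)C(C)(C)O2)c(OS(=O)(=O)c2ccc(C)cc2)c1
F2 | step 8 | 1-(2-hydroxy-3,4,5,6-tetramethoxyphenyl)-3-[4-methoxy-2-(tosyloxy)phenyl]prop-2-yn-1-one | COc1ccc(C#CC(=O)c2c(O)c(OC)c(OC)c(OC)c2OC)c(OS(=O)(=O)c2ccc(C)cc2)c1
F3 | step 8 | 5,6,7,8-tetramethoxy-2-[4-methoxy-2-(tosyloxy)phenyl]chromen-4-one | COc1ccc(-c2cc(=O)c3c(OC)c(OC)c(OC)c(OC)c3o2)c(OS(=O)(=O)c2ccc(C)cc2)c1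
F4 | step 8 | rac-2,3-epoxy-5,6,7,8-tetramethoxy-2-[4-methoxy-2-(tosyloxy)phenyl]chroman-4-one (cis-fused epoxide, racemic, one enantiomer drawn) | O=C1[C@@H]2O[C@]2(c3ccc(OC)cc3OS(=O)(=O)c3ccc(C)cc3)Oc2c(OC)c(OC)c(OC)c(OC)c12
F5 | step 11 | 3,5-dihydroxy-6,7,8-trimethoxy-2-[4-methoxy-2-(tosyloxy)phenyl]chromen-4-one | COc1ccc(-c2oc3c(OC)c(OC)c(OC)c(O)c3c(=O)c2O)c(OS(=O)(=O)c2ccc(C)cc2)c1
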